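**Plan**

- Retrosynthesis: ring B is opened at C2–C3, with the C3 methyl carried as an exocyclic methylene. C3 and that carbon then form a terminal alkyne on C4, and C2 is the enol carbon of the C1 ethyl ketone. Next the C4–C4a aryl–propargyl bond and the C3–C4 acetylide–aldehyde bond are cut.
- Enabling feature: in ring B, C3 lies between the enolisable C2 (next to the C1 carbonyl on C8a) and the doubly benzylic C4 (on C4a). An alkyne on C4 and an enol at C2, both held ortho on ring A, are therefore partners for a six-membered ring.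
- Forward: O-benzylisovanillin and trimethylsilylacetylene give a racemic propargylic carbonate. It is joined to the arylzinc from iodinated 3,4-dimethoxypropiophenone (ring A with C1, C2 and the C2 methyl). C-desilylation and silyl enol ether formation follow, ring B closes last, and hydrogenation and debenzylation finish.
- Stereochemistry: C4 comes from the ligand in an enantioconvergent nickel coupling. C2 is set relative to C4 in the cyclisation and is also the thermodynamic 2,3-trans centre. C3 comes from hydrogenation anti to the pseudoaxial C4 aryl (3,4-cis).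

Key step: step 6

Remark: which pybox antipode gives the R centre in step 3 is not assumed; it is to be fixed by a first run with both ligand enantiomers and assignment of 9. Tetralone numbering (C1–C4, C4a, C8a) is used for all intermediates.

**Step 1**
Reactants: 1 trimethylsilylacetylene; 2 3-benzyloxy-4-methoxybenzaldehyde
Product: 5 methyl 1-(3-benzyloxy-4-methoxyphenyl)-3-(trimethylsilyl)prop-2-yn-1-yl carbonate (racemic), via lithium trimethylsilylacetylide 3 (not isolated), via lithium propargylic alkoxide 4 (not isolated)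
Conditions: nBuLi, THF, −78 °C; then 2; then ClCO2Me, −78 → 0 °C
Reagents that add atoms: methyl chloroformate, COC(=O)Cl
Why: Acetylide 1,2-addition to the aromatic aldehyde followed by O-acylation of the lithium alkoxide in the same flask should give the carbonate directly; a racemate suffices because step 3 is enantioconvergent.

**Step 2**
Reactants: 6 3,4-dimethoxypropiophenone
Product: 7 1-(2-iodo-4,5-dimethoxyphenyl)propan-1-one
Conditions: I2, CF3CO2Ag, CH2Cl2, 25 °C
Reagents that add atoms: iodine, II
Why: Electrophilic aromatic iodination should occur para to the 3-methoxy group and ortho to the acyl group, the usual site for veratryl ketones and aldehydes, while the silver salt removes iodide so the side chain is not halogenated.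

**Step 3**
Reactants: 5 racemic propargylic carbonate; 7 1-(2-iodo-4,5-dimethoxyphenyl)propan-1-one
Product: 9 1-{2-[(1R)-1-(3-benzyloxy-4-methoxyphenyl)-3-(trimethylsilyl)prop-2-yn-1-yl]-4,5-dimethoxyphenyl}propan-1-one, via arylzinc iodide 8 (not isolated)
Conditions: 7, Zn dust, LiCl, THF, 25–40 °C; then 5, NiCl2·glyme (10 mol %), indanyl-pybox (13 mol %), DME, −20 °C
Reagents that add atoms: none
Why: LiCl-promoted zinc insertion into the aryl iodide tolerates the ketone, and the nickel/pybox enantioconvergent Negishi arylation of a racemic propargylic carbonate should pass through a propargylic radical captured by the chiral aryl-nickel complex, so both enantiomers of 5 converge on the ligand-set R configuration at C4 while the silyl group suppresses allene formation.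

**Step 4**
Reactants: 9 silylalkyne ketone
Product: 10 1-{2-[(1R)-1-(3-benzyloxy-4-methoxyphenyl)prop-2-yn-1-yl]-4,5-dimethoxyphenyl}propan-1-one
Conditions: TBAF, AcOH, THF, 0 °C
Reagents that add atoms: none
Why: Fluoride protiodesilylation of the alkynylsilane under acetic acid buffering should keep the medium non-basic, so the acidic diaryl-propargylic C4–H is not removed and neither propargyl–allene isomerisation nor racemisation is expected.

**Step 5**
Reactants: 10 terminal alkyne ketone
Product: 11 tert-butyl{[(1Z)-1-{2-[(1R)-1-(3-benzyloxy-4-methoxyphenyl)prop-2-yn-1-yl]-4,5-dimethoxyphenyl}prop-1-en-1-yl]oxy}dimethylsilane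
Conditions: TBSOTf, Et3N, CH2Cl2, 0 °C
Reagents that add atoms: tert-butyldimethylsilyl triflate, CC(C)(C)[Si](C)(C)OS(=O)(=O)C(F)(F)F
Why: Soft enolisation (silyl triflate with a tertiary amine) of the ethyl ketone should give the Z silyl enol ether, since that geometry avoids A(1,3) strain between the methyl group and ring A, and the amine is too weak to touch C4–H or the alkyne.

**Step 6**
Reactants: 11 Z silyl enol ether
Product: 12 (2S,4R)-4-(3-benzyloxy-4-methoxyphenyl)-6,7-dimethoxy-2-methyl-3-methylidene-3,4-dihydronaphthalen-1(2H)-one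
Conditions: AuCl(PPh3) (5 mol %), AgBF4 (5 mol %), CH2Cl2/MeOH 10:1, 25 °C
Reagents that add atoms: none
Why: Cationic monovalent gold π-activates the terminal alkyne, C2 of the silyl enol ether adds anti to gold at the internal carbon C3 to give a silyloxocarbenium vinyl-gold species, and methanol then takes up the silyl group and protodeaurates to release the β,γ-unsaturated ketone and the catalyst. The closest known reaction type is the gold-catalysed Conia-ene-type carbocyclisation of silyl enol ethers onto alkynes, established for 5-exo and 6-exo closures. Ring B closes in the 6-exo-dig mode with both enol carbons inside the new ring, favoured over 7-endo-dig because a terminal alkyne is attacked at its internal carbon and ortho-disubstituted ring A holds C2 within reach of C3. The new stereocentre C2 is controlled by C4: the C4 aryl sits pseudoaxial to avoid the peri hydrogen H5 and the gold-bearing vinyl carbon, and the Z enol ether then places the C2 methyl pseudoequatorial, trans to the aryl (2S), which should also be the more stable arrangement. The step needs carbon rather than oxygen attack and no migration of the new double bond into ring B (which would aromatise to a naphthol); the intact TBS enol ether and the neutral, base-free medium should secure both and leave C4–H untouched, and 12 is passed through neutral alumina and used at once.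

**Step 7**
Reactants: 12 3-methylidene tetralone
Product: 13 (2S,3R,4R)-4-(3-benzyloxy-4-methoxyphenyl)-6,7-dimethoxy-2,3-dimethyl-3,4-dihydronaphthalen-1(2H)-one
Conditions: H2 (3 atm), RhCl(PPh3)3 (10 mol %), toluene, 25 °C; then DBU (0.2 equiv), CH2Cl2, 25 °C
Reagents that add atoms: none
Why: Homogeneous hydrogenation of the 1,1-disubstituted alkene should deliver hydrogen to the C3 face opposite the pseudoaxial C4 aryl, setting the C3 methyl cis to the aryl (3R) with little double-bond migration and no loss of the benzyl ether, and the catalytic base converges any C2 epimer on the trans-diequatorial 2,3-dimethyl arrangement.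

**Step 8**
Reactants: 13 benzyl-protected tetralone
Product: 14 (2S,3R,4R)-4-(3-hydroxy-4-methoxyphenyl)-6,7-dimethoxy-2,3-dimethyl-3,4-dihydronaphthalen-1(2H)-one (CNP0170223.1)
Conditions: H2 (1 atm), Pd/C, EtOAc, 25 °C
Reagents that add atoms: none
Why: Hydrogenolysis of the benzyl aryl ether over palladium on carbon under neutral conditions should free the phenol without touching the electron-rich aryl ketone or the three stereocentres.

**Compound list**

1 | trimethylsilylacetylene | C#C[Si](C)(C)C | starting material
2 | 3-benzyloxy-4-methoxybenzaldehyde | COc1ccc(C=O)cc1OCc1ccccc1 | starting material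
3 | lithium trimethylsilylacetylide | [Li]C#C[Si](C)(C)C | intermediate
4 | lithium 1-(3-benzyloxy-4-methoxyphenyl)-3-(trimethylsilyl)prop-2-yn-1-olate (racemic) | [Li]OC(C#C[Si](C)(C)C)c1ccc(OC)c(OCc2ccccc2)c1 | intermediate
5 | methyl 1-(3-benzyloxy-4-methoxyphenyl)-3-(trimethylsilyl)prop-2-yn-1-yl carbonate (racemic) | COC(=O)OC(C#C[Si](C)(C)C)c1ccc(OC)c(OCc2ccccc2)c1 | intermediate
6 | 3,4-dimethoxypropiophenone | CCC(=O)c1ccc(OC)c(OC)c1 | starting material
7 | 1-(2-iodo-4,5-dimethoxyphenyl)propan-1-one | CCC(=O)c1cc(OC)c(OC)cc1I | intermediate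
8 | (4,5-dimethoxy-2-propanoylphenyl)zinc iodide | CCC(=O)c1cc(OC)c(OC)cc1[Zn]I | intermediate
9 | 1-{2-[(1R)-1-(3-benzyloxy-4-methoxyphenyl)-3-(trimethylsilyl)prop-2-yn-1-yl]-4,5-dimethoxyphenyl}propan-1-one | COc1ccc([C@@H](C#C[Si](C)(C)C)c2cc(OC)c(OC)cc2C(=O)CC)cc1OCc1ccccc1 | intermediate
10 | 1-{2-[(1R)-1-(3-benzyloxy-4-methoxyphenyl)prop-2-yn-1-yl]-4,5-dimethoxyphenyl}propan-1-one | COc1ccc([C@@H](C#C)c2cc(OC)c(OC)cc2C(=O)CC)cc1OCc1ccccc1 | intermediate
11 | tert-butyl{[(1Z)-1-{2-[(1R)-1-(3-benzyloxy-4-methoxyphenyl)prop-2-yn-1-yl]-4,5-dimethoxyphenyl}prop-1-en-1-yl]oxy}dimethylsilane | COc1ccc([C@@H](C#C)c2cc(OC)c(OC)cc2/C(O[Si](C)(C)C(C)(C)C)=C/C)cc1OCc1ccccc1 | intermediate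
12 | (2S,4R)-4-(3-benzyloxy-4-methoxyphenyl)-6,7-dimethoxy-2-methyl-3-methylidene-3,4-dihydronaphthalen-1(2H)-one | COc1ccc([C@@H]2c3cc(OC)c(OC)cc3C(=O)[C@@H](C)C2=C)cc1OCc1ccccc1 | intermediate
13 | (2S,3R,4R)-4-(3-benzyloxy-4-methoxyphenyl)-6,7-dimethoxy-2,3-dimethyl-3,4-dihydronaphthalen-1(2H)-one | COc1ccc([C@@H]2c3cc(OC)c(OC)cc3C(=O)[C@@H](C)[C@@H]2C)cc1OCc1ccccc1 | intermediate
14 | (2S,3R,4R)-4-(3-hydroxy-4-methoxyphenyl)-6,7-dimethoxy-2,3-dimethyl-3,4-dihydronaphthalen-1(2H)-one | COc1ccc([C@@H]2c3cc(OC)c(OC)cc3C(=O)[C@@H](C)[C@@H]2C)cc1O | target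

**Step count and risks**

Total step count: 8. Longest linear sequence: 7 steps (steps 2–8 from 6, or steps 1 and 3–8 from 1 and 2).

Steps most likely to fail:

1. Step 3. The arylzinc carries an ortho acyl group that chelates zinc and crowds nickel, so transmetalation may be slow and ligand control weak; propargyl–allenyl scrambling could also divert material. The fallback reverses the roles of the partners, so the hindered ring A becomes the electrophile and an unhindered arylzinc is used. It sets out from 7:
   - Ketalisation (ethylene glycol, TsOH, toluene, reflux) gives 2-ethyl-2-(2-iodo-4,5-dimethoxyphenyl)-1,3-dioxolane F1.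
   - Iodine–lithium exchange (nBuLi, THF, −78 °C) and DMF give 2-(2-ethyl-1,3-dioxolan-2-yl)-4,5-dimethoxybenzaldehyde F2.
   - Addition of 3 and trapping with ClCO2Me give racemic methyl 1-[2-(2-ethyl-1,3-dioxolan-2-yl)-4,5-dimethoxyphenyl]-3-(trimethylsilyl)prop-2-yn-1-yl carbonate F3.
   - Coupling under the same nickel/pybox conditions with (3-benzyloxy-4-methoxyphenyl)zinc iodide F4 (from purchased 2-benzyloxy-4-bromo-1-methoxybenzene, Mg then ZnI2) should give 2-{2-[(1R)-1-(3-benzyloxy-4-methoxyphenyl)-3-(trimethylsilyl)prop-2-yn-1-yl]-4,5-dimethoxyphenyl}-2-ethyl-1,3-dioxolane F5.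
   - PPTS in wet acetone releases the ketone, and the route is rejoined at 9.

2. Step 6. The silyl group may be lost before the C–C bond forms, after which the ketone oxygen rather than C2 attacks the activated alkyne; acid traces may also move the new double bond into ring B. The fallback forms the same C2–C3 bond by a radical route without a carbophilic Lewis acid. It sets out from 11: NBS (THF, −78 °C) gives 2-bromo-1-{2-[(1R)-1-(3-benzyloxy-4-methoxyphenyl)prop-2-yn-1-yl]-4,5-dimethoxyphenyl}propan-1-one F6 as both C2 epimers. Slow addition of Bu3SnH with AIBN (benzene, 80 °C) should generate the C2 radical, which closes 6-exo-dig onto C3, and the vinyl radical is reduced. The route is rejoined at 12.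

3. Step 7. The exocyclic alkene may migrate into ring B on a rhodium hydride and aromatise irreversibly, or face selectivity may be incomplete. The fallback removes the enolisable ketone first and uses a metal-free reductant. It sets out from 12:
   - Luche reduction (NaBH4, CeCl3·7H2O, MeOH, −78 °C) gives (2S,4R)-4-(3-benzyloxy-4-methoxyphenyl)-6,7-dimethoxy-2-methyl-3-methylidene-1,2,3,4-tetrahydronaphthalen-1-ol F7 (C1 epimers), which can no longer tautomerise to a naphthol.
   - Diimide (dipotassium azodicarboxylate KO2CN=NCO2K, AcOH, MeOH) should add hydrogen anti to the C4 aryl to give (2S,3R,4R)-4-(3-benzyloxy-4-methoxyphenyl)-6,7-dimethoxy-2,3-dimethyl-1,2,3,4-tetrahydronaphthalen-1-ol F8 (C1 epimers).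
   - Dess–Martin oxidation and brief DBU treatment rejoin the route at 13.

**Further compounds**

F1 | step 3 | 2-ethyl-2-(2-iodo-4,5-dimethoxyphenyl)-1,3-dioxolane | CCC1(OCCO1)c1cc(OC)c(OC)cc1I
F2 | step 3 | 2-(2-ethyl-1,3-dioxolan-2-yl)-4,5-dimethoxybenzaldehyde | CCC1(OCCO1)c1cc(OC)c(OC)cc1C=O
F3 | step 3 | methyl 1-[2-(2-ethyl-1,3-dioxolan-2-yl)-4,5-dimethoxyphenyl]-3-(trimethylsilyl)prop-2-yn-1-yl carbonate (racemic) | COC(=O)OC(C#C[Si](C)(C)C)c1cc(OC)c(OC)cc1C1(CC)OCCO1
F4 | step 3 | (3-benzyloxy-4-methoxyphenyl)zinc iodide | COc1ccc([Zn]I)cc1OCc1ccccc1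
F5 | step 3 | 2-{2-[(1R)-1-(3-benzyloxy-4-methoxyphenyl)-3-(trimethylsilyl)prop-2-yn-1-yl]-4,5-dimethoxyphenyl}-2-ethyl-1,3-dioxolane | COc1ccc([C@@H](C#C[Si](C)(C)C)c2cc(OC)c(OC)cc2C2(CC)OCCO2)cc1OCc1ccccc1
F6 | step 6 | 2-bromo-1-{2-[(1R)-1-(3-benzyloxy-4-methoxyphenyl)prop-2-yn-1-yl]-4,5-dimethoxyphenyl}propan-1-one (both C2 epimers) | COc1ccc([C@@H](C#C)c2cc(OC)c(OC)cc2C(=O)C(C)Br)cc1OCc1ccccc1
F7 | step 7 | (2S,4R)-4-(3-benzyloxy-4-methoxyphenyl)-6,7-dimethoxy-2-methyl-3-methylidene-1,2,3,4-tetrahydronaphthalen-1-ol (C1 epimers) | COc1ccc([C@@H]2c3cc(OC)c(OC)cc3C(O)[C@@H](C)C2=C)cc1OCc1ccccc1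
F8 | step 7 | (2S,3R,4R)-4-(3-benzyloxy-4-methoxyphenyl)-6,7-dimethoxy-2,3-dimethyl-1,2,3,4-tetrahydronaphthalen-1-ol (C1 epimers) | COc1ccc([C@@H]2c3cc(OC)c(OC)cc3C(O)[C@@H](C)[C@@H]2C)cc1OCc1ccccc1
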